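## Retrosynthetic overview

- Target 17 ⇐ dimethoxyquinone 15 (hydrolysis of the two vinylogous methyl esters) ⇐ arene 14 (oxidative demethylation). The quinone is carried as a 1,2,4,5-tetramethoxybenzene until the chain is complete.
- Key disconnection: C10'–C11' of the side chain (numbered C1' on the ring to C19'). It is made by a reductive Ni/Co cross-electrophile coupling of primary bromide 6 (C10') with primary tosylate 13 (C11'). Both carbons are electrophilic, so this is a like-polarity union with no preformed organometallic.
- Enabling feature: C10' lies ten CH2 groups from the six-membered ring and C11' three CH2 groups before the C14'=C15' E-alkene. Both are unhindered primary sp3 carbons, the C11' radical is a pent-4-enyl radical with no fast cyclisation mode, and the tetramethoxybenzene ring (unlike the quinone) is inert to low-valent Ni/Co/Mn.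
- 6 ⇐ two successive ortho-lithiations of 1,2,4,5-tetramethoxybenzene (MeI, then 1,10-dibromodecane). 13 ⇐ Johnson–Claisen rearrangement of hept-1-en-3-ol (sets C14'=C15' as E, makes C11' the ester carbon), reduction, tosylation.
- Rings: none is formed. The single six-membered carbocycle is bought as the arene, and only its oxidation level changes (arene → quinone) at the end.

Key step: step 6

Remark: the target has no stereocentre; the only stereochemical element is the E geometry of C14'=C15'. Racemic hept-1-en-3-ol is used because its stereocentre is destroyed in step 3.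

## Route

Step 1
Reactants: 1 1,2,4,5-tetramethoxybenzene
Product: 3 1,2,4,5-tetramethoxy-3-methylbenzene, via (2,3,5,6-tetramethoxyphenyl)lithium 2 (not isolated)
Conditions: n-BuLi (1.05 equiv), THF, 0 °C to rt; then MeI, −78 °C to rt
Reagents that add atoms: iodomethane, CI
Why: Directed ortho-metalation at a ring CH flanked by two methoxy groups followed by SN2 methylation of the aryllithium should give 3, the two ring CH positions being equivalent and dimetalation being held back by the stoichiometry of the base.

Step 2
Reactants: 3 1,2,4,5-tetramethoxy-3-methylbenzene, 4 1,10-dibromodecane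
Product: 6 1-(10-bromodecyl)-2,3,5,6-tetramethoxy-4-methylbenzene, via (2,3,5,6-tetramethoxy-4-methylphenyl)lithium 5 (not isolated)
Conditions: n-BuLi, TMEDA, THF, 0 °C to rt; then cannulated into 4 (5 equiv), THF, −78 °C to rt
Reagents that add atoms: none
Why: A second directed ortho-metalation at the last ring CH and SN2 alkylation of the aryllithium by one end of the excess α,ω-dibromide (inverse addition suppresses double arylation) should leave the other C–Br as the C10' handle.

Step 3
Reactants: 7 hept-1-en-3-ol (racemic), 8 triethyl orthoacetate
Product: 11 ethyl (E)-non-4-enoate, via mixed orthoester 9 (not isolated), via ketene acetal 10 (not isolated)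
Conditions: 8 (5 equiv), EtCO2H (cat.), 140 °C, EtOH distilled off
Reagents that add atoms: none
Why: Johnson–Claisen rearrangement: acid-catalysed exchange and loss of ethanol give the ketene acetal, whose [3,3]-sigmatropic shift through a chair transition state with the butyl group equatorial should form the new alkene (C14'=C15' of the target) as the E isomer while the carbinol stereocentre is destroyed.

Step 4
Reactants: 11 ethyl (E)-non-4-enoate
Product: 12 (E)-non-4-en-1-ol
Conditions: LiAlH4, Et2O, 0 °C to rt; Fieser work-up
Reagents that add atoms: none
Why: Hydride reduction of the ester (LiAlH4) should turn the ester carbon into the C11' primary carbinol without touching the isolated E-alkene.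

Step 5
Reactants: 12 (E)-non-4-en-1-ol
Product: 13 (E)-non-4-en-1-yl 4-methylbenzenesulfonate
Conditions: TsCl, Et3N, DMAP (cat.), CH2Cl2, 0 °C to rt
Reagents that add atoms: 4-methylbenzenesulfonyl chloride, Cc1ccc(cc1)S(=O)(=O)Cl
Why: DMAP-catalysed O-sulfonylation of the primary alcohol should install on C11' a leaving group that differs from the bromide on C10', with no stereocentre or alkene involved.

Step 6
Reactants: 6 1-(10-bromodecyl)-2,3,5,6-tetramethoxy-4-methylbenzene, 13 (E)-non-4-en-1-yl 4-methylbenzenesulfonate
Product: 14 1,2,4,5-tetramethoxy-3-methyl-6-[(E)-nonadec-14-en-1-yl]benzene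
Conditions: 13 (1.5 equiv), NiCl2·glyme (10 mol%), dtbbpy (10 mol%), vitamin B12 (5 mol%), Mn powder (3 equiv), DMA, 30 °C, Ar
Reagents that add atoms: none
Why: Mn should reduce the Ni(II)/bipyridine complex and vitamin B12 to low-valent Ni and cob(I)alamin; Ni takes up the C10'–Br terminus of 6 by halogen abstraction and radical rebound, while the supernucleophilic Co(I) displaces the tosylate of 13 by SN2 to a non-4-enyl–Co(III) species whose weak Co–C bond passes the non-4-enyl radical to the alkyl–Ni centre, and reductive elimination from the dialkyl–Ni(III) forms the C10'–C11' bond. The closest known reaction type is the Ni/Co dual-catalysed reductive C(sp3)–C(sp3) cross-electrophile coupling of primary alkyl halides with primary alkyl tosylates. No ring is closed and no stereocentre is created. The step needs cross- over homo-coupling, which is secured by the two different leaving groups (bromide on C10', tosylate on C11'), each activated by its own catalyst, and by a slight excess of the simpler partner 13; the homodimers (a C18 diene hydrocarbon and a bis-arene) differ strongly from 14 in polarity and size. It also needs the E geometry of C14'=C15' to survive, which is secured because the C11' radical is a pent-4-enyl radical whose only cyclisation modes (4-exo, 5-endo) are slow and the alkene is neither allylic nor conjugated to the reacting carbon. The tetramethoxybenzene ring is inert to the low-valent metals, which is why the coupling precedes the unveiling of the quinone.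

Step 7
Reactants: 14 1,2,4,5-tetramethoxy-3-methyl-6-[(E)-nonadec-14-en-1-yl]benzene
Product: 15 2,5-dimethoxy-3-methyl-6-[(E)-nonadec-14-en-1-yl]cyclohexa-2,5-diene-1,4-dione
Conditions: CAN (2.5 equiv), MeCN/H2O (2:1), 0 °C, short reaction time
Reagents that add atoms: water, O
Why: CAN oxidative demethylation (two one-electron oxidations of the electron-rich arene, ipso attack of water at two para methoxy-bearing carbons, loss of two MeOH) should give the 2,5-dimethoxy-1,4-benzoquinone, the four-fold methoxy symmetry making both possible para-quinones the same compound and the isolated alkene being far less oxidisable than the arene.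

Step 8
Reactants: 15 2,5-dimethoxy-3-methyl-6-[(E)-nonadec-14-en-1-yl]cyclohexa-2,5-diene-1,4-dione
Product: 17 2,5-dihydroxy-3-methyl-6-[(E)-nonadec-14-en-1-yl]cyclohexa-2,5-diene-1,4-dione, via disodium quinone-diolate 16 (not isolated)
Conditions: 2 M NaOH, EtOH, 70 °C, N2; then 2 M HCl, 0 °C
Reagents that add atoms: sodium hydroxide, [Na+].[OH-]
Why: Saponification of the two vinylogous methyl esters by addition–elimination of hydroxide, driven by formation of the doubly vinylogous carboxylate dianion, followed by acidification should give the dihydroxyquinone with the remote E-alkene untouched.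

## Compound list

1 | 1,2,4,5-tetramethoxybenzene | COc1cc(OC)c(OC)cc1OC | starting material
2 | (2,3,5,6-tetramethoxyphenyl)lithium | [Li]c1c(OC)c(OC)cc(OC)c1OC | intermediate
3 | 1,2,4,5-tetramethoxy-3-methylbenzene | Cc1c(OC)c(OC)cc(OC)c1OC | intermediate
4 | 1,10-dibromodecane | BrCCCCCCCCCCBr | starting material
5 | (2,3,5,6-tetramethoxy-4-methylphenyl)lithium | [Li]c1c(OC)c(OC)c(C)c(OC)c1OC | intermediate
6 | 1-(10-bromodecyl)-2,3,5,6-tetramethoxy-4-methylbenzene | Cc1c(OC)c(OC)c(CCCCCCCCCCBr)c(OC)c1OC | intermediate
7 | hept-1-en-3-ol (racemic) | CCCCC(O)C=C | starting material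
8 | triethyl orthoacetate | CC(OCC)(OCC)OCC | starting material
9 | 3-(1,1-diethoxyethoxy)hept-1-ene (mixed orthoester) | CCCCC(OC(C)(OCC)OCC)C=C | intermediate
10 | 3-[(1-ethoxyethenyl)oxy]hept-1-ene (ketene acetal) | CCCCC(OC(=C)OCC)C=C | intermediate
11 | ethyl (E)-non-4-enoate | CCCC/C=C/CCC(=O)OCC | intermediate
12 | (E)-non-4-en-1-ol | CCCC/C=C/CCCO | intermediate
13 | (E)-non-4-en-1-yl 4-methylbenzenesulfonate | CCCC/C=C/CCCOS(=O)(=O)c1ccc(C)cc1 | intermediate
14 | 1,2,4,5-tetramethoxy-3-methyl-6-[(E)-nonadec-14-en-1-yl]benzene | CCCC/C=C/CCCCCCCCCCCCCc1c(OC)c(OC)c(C)c(OC)c1OC | intermediate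
15 | 2,5-dimethoxy-3-methyl-6-[(E)-nonadec-14-en-1-yl]cyclohexa-2,5-diene-1,4-dione | CCCC/C=C/CCCCCCCCCCCCCC1=C(OC)C(=O)C(C)=C(OC)C1=O | intermediate
16 | disodium 2-methyl-5-[(E)-nonadec-14-en-1-yl]-3,6-dioxocyclohexa-1,4-diene-1,4-diolate | CCCC/C=C/CCCCCCCCCCCCCC1=C([O-])C(=O)C(C)=C([O-])C1=O.[Na+].[Na+] | intermediate
17 | 2,5-dihydroxy-3-methyl-6-[(E)-nonadec-14-en-1-yl]cyclohexa-2,5-diene-1,4-dione | CCCC/C=C/CCCCCCCCCCCCCC1=C(O)C(=O)C(C)=C(O)C1=O | target

## Step count and risks

Total step count: 8. Longest linear sequence: 6 steps (steps 3, 4, 5, 6, 7, 8); the arene branch (steps 1, 2) joins at step 6.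

Steps most likely to fail:

Step 6. Homocoupling of either electrophile, hydrodehalogenation, or β-hydride loss from the alkyl–metal intermediates may outrun the cross-coupling. The fallback replaces the reductive radical coupling by a polar, copper-catalysed alkyl–alkyl coupling. It sets out from 6, which is converted with Mg turnings in THF into the Grignard reagent [10-(2,3,5,6-tetramethoxy-4-methylphenyl)decyl]magnesium bromide F1. F1 is then coupled with tosylate 13 under Li2CuCl4 catalysis (THF, −78 °C to rt; Kochi–Schlosser-type SN2 displacement by an alkylcuprate). The remote alkene and the aryl ethers are inert to these conditions, and the route is rejoined at 14.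

Step 7. Over-oxidation, attack of the oxidant on the C14'=C15' alkene, or partial formation of the ortho-quinone may erode the oxidative demethylation. The fallback avoids a strong oxidant. It sets out from 14, which is exhaustively demethylated with BBr3 (CH2Cl2, −78 to 0 °C, cold quench) to 3-methyl-6-[(E)-nonadec-14-en-1-yl]benzene-1,2,4,5-tetrol F2. This electron-rich tetrol should be oxidised by air during a buffered work-up (O2, EtOAc/pH 7 buffer) directly to the dihydroxyquinone. The route is rejoined at 17, bypassing 15 and 16.

Step 2. Slow SN2 displacement by the hindered aryllithium may let E2 elimination of HBr or double arylation of the dibromide compete. The fallback replaces the alkylation by a carbonyl addition and deoxygenation. It sets out from 3: aryllithium 5 is generated as before and added at −78 °C to 10-bromodecanal F3 (from oxidation of commercial 10-bromodecan-1-ol). 1,2-Addition, much faster than attack at C–Br, gives 10-bromo-1-(2,3,5,6-tetramethoxy-4-methylphenyl)decan-1-ol F4. Ionic hydrogenation of the electron-rich benzylic alcohol (Et3SiH, TFA, CH2Cl2, 0 °C) removes the hydroxyl, and the route is rejoined at 6.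

## Further compounds

F1 | step 6 | [10-(2,3,5,6-tetramethoxy-4-methylphenyl)decyl]magnesium bromide | Cc1c(OC)c(OC)c(CCCCCCCCCC[Mg]Br)c(OC)c1OC
F2 | step 7 | 3-methyl-6-[(E)-nonadec-14-en-1-yl]benzene-1,2,4,5-tetrol | CCCC/C=C/CCCCCCCCCCCCCc1c(O)c(O)c(C)c(O)c1O
F3 | step 2 | 10-bromodecanal | O=CCCCCCCCCCBr
F4 | step 2 | 10-bromo-1-(2,3,5,6-tetramethoxy-4-methylphenyl)decan-1-ol | Cc1c(OC)c(OC)c(C(O)CCCCCCCCCBr)c(OC)c1OC
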